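**Plan**

- The target is 2-(2,4-dihydroxy-5-methoxyphenyl)-5,6,7,8-tetramethoxy-4H-chromen-4-one. The retrosynthesis first returns the two phenols to benzyl ethers, then opens O1–C2 of the pyranone (ring C) to an o-hydroxyaryl ynone.
- The ynone is cut at C8a–O1 and C4a–C4 together, giving an aryne and an arylpropiolic acid. The acid is cut at C2–C1' into an aryl iodide and propiolic acid.
- Enabling feature: C4a and C8a are adjacent carbons of ring A, and the other four ring carbons (C5, C6, C7, C8) all carry methoxy. The aryne is therefore mirror-symmetric, and either of its carbons may take O1 while the other takes C4.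
- Forward: ring A is prepared as an o-silylaryl triflate (steps 1–5) and ring B as the arylpropiolic acid (steps 6–9). The two are joined in step 10 without ring formation, ring C closes in step 11 (6-endo), and the benzyl groups are removed in step 12.
- Stereochemistry: the target has no stereogenic element, so nothing has to be controlled.

Key step: step 10

Remark: compounds 1, 10 and 15 are taken as catalogue chemicals.

**Route**

Step 1
Reactants: 1 1,2,3,4-tetramethoxybenzene
Product: 2 2,3,4,5-tetramethoxybenzaldehyde
Conditions: POCl3, DMF, 0 → 80 °C; then ice-water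
Reagents that add atoms: N,N-dimethylformamide, CN(C)C=O; water, O
Why: Vilsmeier–Haack formylation of an electron-rich arene whose two free positions are equivalent and each ortho and para to methoxy groups, so a single aldehyde is expected.

Step 2
Reactants: 2 2,3,4,5-tetramethoxybenzaldehyde
Product: 4 2,3,4,5-tetramethoxyphenol, via aryl formate 3 (not isolated)
Conditions: mCPBA, CH2Cl2, 0 °C → rt; then crude formate, K2CO3 (cat.), MeOH, rt
Reagents that add atoms: 3-chloroperoxybenzoic acid, OOC(=O)c1cccc(Cl)c1
Why: Baeyer–Villiger (Dakin-type) oxidation in which the electron-rich aryl group migrates to give the formate, which catalytic carbonate in methanol transesterifies to the phenol.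

Step 3
Reactants: 4 2,3,4,5-tetramethoxyphenol
Product: 5 2-bromo-3,4,5,6-tetramethoxyphenol
Conditions: NBS, CH2Cl2 (anhydrous), −78 → 0 °C
Reagents that add atoms: N-bromosuccinimide, O=C1CCC(=O)N1Br
Why: Electrophilic aromatic bromination at the only unsubstituted ring carbon, which lies ortho to the hydroxyl group, with low temperature and exclusion of water meant to hold back oxidation to a quinone.

Step 4
Reactants: 5 2-bromo-3,4,5,6-tetramethoxyphenol
Product: 6 (2-bromo-3,4,5,6-tetramethoxyphenoxy)trimethylsilane
Conditions: HMDS, THF, 70 °C; volatiles removed in vacuo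
Reagents that add atoms: hexamethyldisilazane, C[Si](C)(C)N[Si](C)(C)C
Why: O-silylation of a phenol with HMDS, driven by loss of ammonia, places the silyl group where it can migrate in the next step.

Step 5
Reactants: 6 (2-bromo-3,4,5,6-tetramethoxyphenoxy)trimethylsilane
Product: 9 2,3,4,5-tetramethoxy-6-(trimethylsilyl)phenyl trifluoromethanesulfonate, via aryllithium 7 (not isolated), via lithium silylphenoxide 8 (not isolated)
Conditions: n-BuLi, THF, −100 °C; then Tf2O, −100 °C → rt
Reagents that add atoms: trifluoromethanesulfonic anhydride, O=S(=O)(OS(=O)(=O)C(F)(F)F)C(F)(F)F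
Why: Bromine–lithium exchange gives an ortho-lithio silyl ether that undergoes 1,3 O→C silyl migration (retro-Brook rearrangement), and the lithium phenoxide so formed is trapped as its triflate, the standard entry to o-silylaryl triflates.

Step 6
Reactants: 10 3-(benzyloxy)-4-methoxybenzaldehyde
Product: 12 3-(benzyloxy)-4-methoxyphenol, via aryl formate 11 (not isolated)
Conditions: mCPBA, CH2Cl2, rt; then crude formate, K2CO3 (cat.), MeOH, rt
Reagents that add atoms: 3-chloroperoxybenzoic acid, OOC(=O)c1cccc(Cl)c1
Why: Baeyer–Villiger oxidation with aryl migration favoured by the para methoxy group, followed by methanolysis of the formate.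

Step 7
Reactants: 12 3-(benzyloxy)-4-methoxyphenol
Product: 13 2,4-bis(benzyloxy)-1-methoxybenzene
Conditions: BnBr, K2CO3, DMF, 60 °C
Reagents that add atoms: benzyl bromide, BrCc1ccccc1
Why: Williamson etherification of the phenoxide with a benzylic halide.

Step 8
Reactants: 13 2,4-bis(benzyloxy)-1-methoxybenzene
Product: 14 1,5-bis(benzyloxy)-2-iodo-4-methoxybenzene
Conditions: NIS, TFA (cat.), MeCN, 0 °C → rt
Reagents that add atoms: N-iodosuccinimide, O=C1CCC(=O)N1I
Why: Electrophilic aromatic iodination at the carbon para to one benzyloxy group and ortho to the other, the most activated open site, since the carbon between the two benzyloxy groups is shielded and the carbon beside the methoxy group has only one donor.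

Step 9
Reactants: 14 1,5-bis(benzyloxy)-2-iodo-4-methoxybenzene; 15 propiolic acid (prop-2-ynoic acid)
Product: 16 3-[2,4-bis(benzyloxy)-5-methoxyphenyl]prop-2-ynoic acid
Conditions: Pd(PPh3)4 (5 mol%), DBU, DMSO, 35 °C; then 1 M HCl
Reagents that add atoms: none
Why: Copper-free Sonogashira-type alkynylation of an aryl iodide with propiolic acid, run near ambient temperature and without copper so that the alkynyl carboxylate couples at its C–H terminus without decarboxylation.

Step 10
Reactants: 16 3-[2,4-bis(benzyloxy)-5-methoxyphenyl]prop-2-ynoic acid; 9 2,3,4,5-tetramethoxy-6-(trimethylsilyl)phenyl trifluoromethanesulfonate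
Product: 19 3-[2,4-bis(benzyloxy)-5-methoxyphenyl]-1-(2-hydroxy-3,4,5,6-tetramethoxyphenyl)prop-2-yn-1-one, via caesium arylpropiolate 17 (not isolated), via tetramethoxybenzyne 18 (not isolated)
Conditions: 16, Cs2CO3 (0.5 equiv), MeOH, then evaporation and drying (toluene azeotrope, vacuum); 9 (0.85 equiv, added slowly), CsF, 18-crown-6, THF, 25 °C; AcOH, 0 °C
Reagents that add atoms: none
Why: Fluoride removes the trimethylsilyl group of 9 and triflate departs, releasing the mirror-symmetric aryne 18 in the presence of carboxylate 17. A carboxylate oxygen adds to one aryne carbon, and the aryl anion generated on the neighbouring carbon attacks its own ester carbonyl through a four-membered tetrahedral alkoxide that opens to the o-acyl phenoxide, so the C8a–O1 and C4a–C4 bonds of the later chromone arise in one operation. The closest known reaction type is the fluoride-mediated insertion of arynes into the C–O bond of carboxylic acids to give o-hydroxyaryl ketones, arylpropiolic acids included. No ring closes and no stereocentre forms, because addition of the phenoxide to the alkyne would create an unstabilised in-plane vinyl anion and cannot proceed without a proton donor, and the cold acetic acid quench then releases the neutral ynone. The step needs acyl transfer to outrun protonation of the aryl anion, which would stop at the aryl ester, and this is secured by the pre-dried caesium salt in aprotic THF with no acidic hydrogen present, while keeping 17 in slight excess over 9 limits a second arylation of the hindered product phenoxide. Regioselectivity does not arise, since the methoxy groups on C5 to C8 make the two aryne carbons equivalent.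

Step 11
Reactants: 19 3-[2,4-bis(benzyloxy)-5-methoxyphenyl]-1-(2-hydroxy-3,4,5,6-tetramethoxyphenyl)prop-2-yn-1-one
Product: 21 2-[2,4-bis(benzyloxy)-5-methoxyphenyl]-5,6,7,8-tetramethoxy-4H-chromen-4-one, via diethylamino enone 20 (not isolated)
Conditions: Et2NH, EtOH, rt → 78 °C
Reagents that add atoms: none
Why: Conjugate addition of the secondary amine to the ynone gives a β-amino enone in which only the β-carbon is electrophilic, and the phenol then displaces the amine by addition–elimination (6-endo-trig oxa-Michael closure), which shuts out the 5-exo path to an aurone.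

Step 12
Reactants: 21 2-[2,4-bis(benzyloxy)-5-methoxyphenyl]-5,6,7,8-tetramethoxy-4H-chromen-4-one
Product: 22 2-(2,4-dihydroxy-5-methoxyphenyl)-5,6,7,8-tetramethoxy-4H-chromen-4-one
Conditions: H2 (1 atm), Pd/C, EtOAc–MeOH, rt
Reagents that add atoms: none
Why: Hydrogenolysis of the two benzyl aryl ethers over palladium on carbon at atmospheric pressure, under which the aryl methyl ethers and the chromone C2=C3 bond are expected to persist; a Lewis acid is avoided because it would also cleave the 5-methoxy group next to the carbonyl.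

**Compound list**

1 | 1,2,3,4-tetramethoxybenzene | COc1ccc(OC)c(OC)c1OC | starting material
2 | 2,3,4,5-tetramethoxybenzaldehyde | COc1cc(C=O)c(OC)c(OC)c1OC | intermediate
3 | 2,3,4,5-tetramethoxyphenyl formate | COc1cc(OC=O)c(OC)c(OC)c1OC | intermediate
4 | 2,3,4,5-tetramethoxyphenol | COc1cc(O)c(OC)c(OC)c1OC | intermediate
5 | 2-bromo-3,4,5,6-tetramethoxyphenol | COc1c(OC)c(OC)c(Br)c(O)c1OC | intermediate
6 | (2-bromo-3,4,5,6-tetramethoxyphenoxy)trimethylsilane | COc1c(OC)c(OC)c(Br)c(O[Si](C)(C)C)c1OC | intermediate
7 | [2,3,4,5-tetramethoxy-6-(trimethylsilyloxy)phenyl]lithium | COc1c(OC)c(OC)c([Li])c(O[Si](C)(C)C)c1OC | intermediate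
8 | lithium 2,3,4,5-tetramethoxy-6-(trimethylsilyl)phenoxide | [Li+].[O-]c1c(OC)c(OC)c(OC)c(OC)c1[Si](C)(C)C | intermediate
9 | 2,3,4,5-tetramethoxy-6-(trimethylsilyl)phenyl trifluoromethanesulfonate | COc1c(OC)c(OC)c(OS(=O)(=O)C(F)(F)F)c([Si](C)(C)C)c1OC | intermediate
10 | 3-(benzyloxy)-4-methoxybenzaldehyde (O-benzylisovanillin) | COc1ccc(C=O)cc1OCc1ccccc1 | starting material
11 | 3-(benzyloxy)-4-methoxyphenyl formate | COc1ccc(OC=O)cc1OCc1ccccc1 | intermediate
12 | 3-(benzyloxy)-4-methoxyphenol | COc1ccc(O)cc1OCc1ccccc1 | intermediate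
13 | 2,4-bis(benzyloxy)-1-methoxybenzene | COc1ccc(OCc2ccccc2)cc1OCc1ccccc1 | intermediate
14 | 1,5-bis(benzyloxy)-2-iodo-4-methoxybenzene | COc1cc(I)c(OCc2ccccc2)cc1OCc1ccccc1 | intermediate
15 | propiolic acid (prop-2-ynoic acid) | C#CC(=O)O | starting material
16 | 3-[2,4-bis(benzyloxy)-5-methoxyphenyl]prop-2-ynoic acid | COc1cc(C#CC(=O)O)c(OCc2ccccc2)cc1OCc1ccccc1 | intermediate
17 | caesium 3-[2,4-bis(benzyloxy)-5-methoxyphenyl]prop-2-ynoate | [Cs+].COc1cc(C#CC(=O)[O-])c(OCc2ccccc2)cc1OCc1ccccc1 | intermediate
18 | 3,4,5,6-tetramethoxybenzyne (1,2-didehydro-3,4,5,6-tetramethoxybenzene) | COC1=C(OC)C(OC)=C(OC)C#C1 | intermediate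
19 | 3-[2,4-bis(benzyloxy)-5-methoxyphenyl]-1-(2-hydroxy-3,4,5,6-tetramethoxyphenyl)prop-2-yn-1-one | COc1c(OC)c(OC)c(OC)c(O)c1C(=O)C#Cc1cc(OC)c(OCc2ccccc2)cc1OCc1ccccc1 | intermediate
20 | (E)-3-[2,4-bis(benzyloxy)-5-methoxyphenyl]-3-(diethylamino)-1-(2-hydroxy-3,4,5,6-tetramethoxyphenyl)prop-2-en-1-one | CCN(CC)/C(=C/C(=O)c1c(O)c(OC)c(OC)c(OC)c1OC)c1cc(OC)c(OCc2ccccc2)cc1OCc1ccccc1 | intermediate
21 | 2-[2,4-bis(benzyloxy)-5-methoxyphenyl]-5,6,7,8-tetramethoxy-4H-chromen-4-one | COc1cc(-c2cc(=O)c3c(OC)c(OC)c(OC)c(OC)c3o2)c(OCc2ccccc2)cc1OCc1ccccc1 | intermediate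
22 | 2-(2,4-dihydroxy-5-methoxyphenyl)-5,6,7,8-tetramethoxy-4H-chromen-4-one | COc1cc(-c2cc(=O)c3c(OC)c(OC)c(OC)c(OC)c3o2)c(O)cc1O | target

**Count**

Total steps: 12. Longest linear sequence: 8 steps (steps 1–5, 10, 11, 12). The ring B branch (steps 6–9) joins at step 10.

**Steps most likely to fail**

1. Step 10. The aryl anion may be protonated before it reaches the ester carbonyl, so the sequence would stop at simple O-arylation, or the product phenoxide may add to a second aryne. The fallback builds the flavone by the chalcone route, setting out from 4 and 13 and rejoining at 21.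
   - Phenol 4 would be C-acetylated at its free ortho carbon (AcOH, BF3·OEt2, 90 °C; Friedel–Crafts/Fries acylation) to give 1-(2-hydroxy-3,4,5,6-tetramethoxyphenyl)ethan-1-one F1.
   - Ether 13 would be formylated (POCl3, DMF) at the carbon that step 8 iodinates, to give 2,4-bis(benzyloxy)-5-methoxybenzaldehyde F2.
   - Claisen–Schmidt condensation of the two (KOH, EtOH, rt) should give (E)-3-[2,4-bis(benzyloxy)-5-methoxyphenyl]-1-(2-hydroxy-3,4,5,6-tetramethoxyphenyl)prop-2-en-1-one F3.
   - Oxidative cyclisation with I2 (cat.) in DMSO at 120 °C should close ring C to 21, from which step 12 proceeds unchanged.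

2. Step 9. The alkynyl carboxylate may lose CO2 under the coupling conditions, and the terminal alkyne so formed would couple a second time. The fallback brings in the carboxyl carbon last, setting out from 14 and rejoining at 16.
   - Iodide 14 would be coupled with ethynyltrimethylsilane (Pd(PPh3)2Cl2, CuI, Et3N, THF, rt) to give {[2,4-bis(benzyloxy)-5-methoxyphenyl]ethynyl}trimethylsilane F4.
   - Desilylation (K2CO3, MeOH) would give 1,5-bis(benzyloxy)-2-ethynyl-4-methoxybenzene F5.
   - Deprotonation (n-BuLi, THF, −78 °C) and quenching with CO2 should then give acid 16.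

3. Step 3. The very electron-rich phenol may be oxidised, with loss of a methyl group to a quinone, in competition with ring substitution. The fallback installs silicon by directed metalation and avoids any electrophilic halogen, setting out from 4 and rejoining at 9, so that steps 4 and 5 are also bypassed.
   - Phenol 4 would be treated with isopropyl isocyanate (Et3N, CH2Cl2) to give 2,3,4,5-tetramethoxyphenyl N-isopropylcarbamate F6.
   - In-flask N-silylation (TBSOTf, TMEDA, Et2O), carbamate-directed ortho-lithiation (n-BuLi, TMEDA, −78 °C), TMSCl and acidic work-up should give 2,3,4,5-tetramethoxy-6-(trimethylsilyl)phenyl N-isopropylcarbamate F7.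
   - Carbamate cleavage and triflation in one flask (DBU, Et2NH, MeCN, 40 °C; then PhNTf2) should deliver 9.

**Further compounds**

F1 | step 10 | 1-(2-hydroxy-3,4,5,6-tetramethoxyphenyl)ethan-1-one | CC(=O)c1c(O)c(OC)c(OC)c(OC)c1OC
F2 | step 10 | 2,4-bis(benzyloxy)-5-methoxybenzaldehyde | COc1cc(C=O)c(OCc2ccccc2)cc1OCc1ccccc1
F3 | step 10 | (E)-3-[2,4-bis(benzyloxy)-5-methoxyphenyl]-1-(2-hydroxy-3,4,5,6-tetramethoxyphenyl)prop-2-en-1-one | COc1cc(/C=C/C(=O)c2c(O)c(OC)c(OC)c(OC)c2OC)c(OCc2ccccc2)cc1OCc1ccccc1
F4 | step 9 | {[2,4-bis(benzyloxy)-5-methoxyphenyl]ethynyl}trimethylsilane | COc1cc(C#C[Si](C)(C)C)c(OCc2ccccc2)cc1OCc1ccccc1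
F5 | step 9 | 1,5-bis(benzyloxy)-2-ethynyl-4-methoxybenzene | COc1cc(C#C)c(OCc2ccccc2)cc1OCc1ccccc1
F6 | step 3 | 2,3,4,5-tetramethoxyphenyl N-isopropylcarbamate | COc1cc(OC(=O)NC(C)C)c(OC)c(OC)c1OC
F7 | step 3 | 2,3,4,5-tetramethoxy-6-(trimethylsilyl)phenyl N-isopropylcarbamate | COc1c(OC)c(OC)c(OC(=O)NC(C)C)c([Si](C)(C)C)c1OC
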